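The ring C1–C10–C9–C8–C7–C11 of the cedrane core is read as a masked benzene whose C1 and C7 are spanned by C5–C6, so the core is cut back to an arene bearing a 4-methylpent-3-enyl chain. Because C12 stands on the C11 face of cyclopentane C1–C2–C3–C4–C5, one oxygen can join C12 to C11; the photosubstrate is therefore an (S)-3-substituted 6-methyl-2,3-dihydrobenzofuran. Irradiation adds the olefin across C1 and C7, forming C1–C5 and C6–C7, two five-membered rings and the stereocentres C1, C5 and C7 in one operation. The ether is then cut, C11 deoxygenated, C10 and C15 oxidised and the protected hydroxy acid attached at C10.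

Key step: step 6

Remarks on the chemistry
- Tricyclic compounds carry cedrane numbering: C1 spiro carbon, C2 bearing C12, C3, C4, C5 ring-fusion CH, C6 CMe2, C7 bridgehead CH, C8 bearing C15, C9, C10, C11 one-carbon bridge.
- "2-epi-cedr" means C1, C5 and C7 as in natural (−)-α-cedrene, with C12 on the face of cyclopentane C1–C5 that carries C11. "10S" means the C10 oxygen is equatorial, on the side of the C5–C6 bridge.
- Assumption: the 12-hydroxy-11-ketones 14, 15 and 16 are drawn open-chain; if they rest as the C11/C12 hemiketal the following steps are unchanged.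
- The configuration at the bromine-bearing carbon of 14 and 15 is left undefined, because step 8 erases it.

Step 1
Reactants: 1 2'-hydroxy-4'-methylacetophenone; 2 prenyl bromide (1-bromo-3-methylbut-2-ene)
Product: 3 1-(2-hydroxy-4-methylphenyl)-5-methylhex-4-en-1-one
Conditions: LDA (2.2 equiv), THF, −78 → 0 °C; then 2, −78 °C → rt; dil. HCl
Reagents that add atoms: none
Why: Two equivalents of amide base give the phenoxide–enolate dianion, which is alkylated by the allylic bromide at the enolate carbon (dianion C-alkylation, SN2); no stereocentre is formed.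

Step 2
Reactants: 3 1-(2-hydroxy-4-methylphenyl)-5-methylhex-4-en-1-one
Product: 4 1-[2-(tert-butyldimethylsilyloxy)-4-methylphenyl]-5-methylhex-4-en-1-one
Conditions: TBSCl, imidazole, DMF, rt
Reagents that add atoms: tert-butyldimethylsilyl chloride, CC(C)(C)[Si](C)(C)Cl
Why: Imidazole-promoted O-silylation masks the phenol so that the ylide and the metal hydride catalyst of the next two steps meet no acidic proton.

Step 3
Reactants: 4 1-[2-(tert-butyldimethylsilyloxy)-4-methylphenyl]-5-methylhex-4-en-1-one; 5 methyltriphenylphosphonium bromide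
Product: 7 tert-butyldimethyl[5-methyl-2-(6-methylhepta-1,5-dien-2-yl)phenoxy]silane, via methylenetriphenylphosphorane 6 (not isolated)
Conditions: 5, KHMDS, THF, 0 °C; then 4, 0 °C → rt
Reagents that add atoms: none
Why: Wittig methylenation of the aryl ketone by the non-stabilised ylide gives the 1,1-disubstituted styrene and brings in C12.

Step 4
Reactants: 7 tert-butyldimethyl[5-methyl-2-(6-methylhepta-1,5-dien-2-yl)phenoxy]silane
Product: 10 (S)-2-(2-hydroxy-4-methylphenyl)-6-methylhept-5-en-1-ol, via (S)-pinacol boronate 8 (not isolated), via (S)-silyl ether alcohol 9 (not isolated)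
Conditions: chiral iminopyridine-oxazoline CoCl2 precatalyst (2 mol %, ligand antipode that gives the S product), NaBHEt3 (6 mol %), HBpin, THF, rt; then 3 M NaOH, 30% H2O2, THF/MeOH, 0 °C → rt
Reagents that add atoms: hydrogen peroxide, OO
Why: Cobalt-hydride-catalysed enantioselective anti-Markovnikov hydroboration of a 1,1-disubstituted aryl alkene puts boron on C12 and delivers hydrogen to one face of C2 under ligand control while the trisubstituted olefin stays inert; alkaline peroxide then oxidises the C–B bond and the same hydroxide cleaves the aryl silyl ether.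

Step 5
Reactants: 10 (S)-2-(2-hydroxy-4-methylphenyl)-6-methylhept-5-en-1-ol
Product: 11 (S)-6-methyl-3-(4-methylpent-3-enyl)-2,3-dihydrobenzofuran
Conditions: PPh3, DIAD, THF, 0 °C → rt
Reagents that add atoms: none
Why: Intramolecular Mitsunobu etherification, in which the phenol displaces the activated primary alcohol in a 5-exo-tet closure; C2 is not a reacting centre and keeps its configuration.

Step 6
Reactants: 11 (S)-6-methyl-3-(4-methylpent-3-enyl)-2,3-dihydrobenzofuran
Product: 12 meta photoadduct A (cyclopropane C7–C8–C11, olefin C9=C10, oxygen bridging C11 and C12) plus 13 meta photoadduct B (cyclopropane C1–C10–C11, olefin C8=C9, oxygen bridging C11 and C12), used as the mixture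
Conditions: hν (254 nm, quartz), pentane, 5 mM, degassed, rt
Reagents that add atoms: none
Why: Proposed new method: the singlet-excited arene forms an intramolecular exciplex with the trisubstituted olefin, which bonds to the two ring carbons that flank the oxygen-bearing C11 (C5 to C1 and C6 to C7), and the C11 centre then collapses onto either end of the C8–C9–C10 allyl unit to give the cyclopropanes of 12 and 13. The closest known reaction type is the intramolecular arene–alkene meta photocycloaddition of 5-(2-alkoxyaryl)pent-2-enes with a three-atom tether; what is untested is a donor oxygen tied back to the benzylic carbon in a dihydrofuran, which should help because it holds the chain nearly perpendicular to the arene and makes the three five-membered rings around C1 a low-strain bowl. Bond C1–C5 closes cyclopentane C1–C2–C3–C4–C5 through the three-atom tether, bond C6–C7 closes cyclopentane C1–C5–C6–C7–C11 by bridging two arene carbons and so completes the bicyclo[3.2.1]octane, and bond C11–C8 or C11–C10 closes the three-membered ring. C1 is controlled by C2, since the chain can reach only the arene face on which it stands; C5 and C7 follow from suprafacial addition of the olefin on that face, and C11 together with C8 or C10 from closure of the cyclopropane on the other side of the former ring plane. The step needs bonding at C1 and C7 (the 1,3 mode with respect to the chain-bearing carbon) instead of the ortho mode or the mode across the carbons next to C1, which the donor on C11 and the tether length secure, and it needs one arene face, which C2 secures; the relation of C12 to C11 is fixed by the ether ring, which can only be cis-fused.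

Step 7
Reactants: 12 meta photoadduct A; 13 meta photoadduct B
Product: 14 10-bromo-12-hydroxy-2-epi-cedr-8-en-11-one plus 15 8-bromo-12-hydroxy-2-epi-cedr-9-en-11-one, used as the crude mixture
Conditions: NBS (1.05 equiv), NaHCO3 (buffer), THF/H2O (4:1), 0 °C
Reagents that add atoms: N-bromosuccinimide, O=C1CCC(=O)N1Br; water, O
Why: Electrophilic opening of oxygen-activated vinylcyclopropanes: Br+ adds to the olefin terminus remote from the three-membered ring (C10 in 12, C8 in 13), the cyclopropane bond to C11 breaks with push from oxygen, and water captures the oxocarbenium ion to free the C11 ketone and the C12 alcohol, leaving C1, C2, C5 and C7 untouched.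

Step 8
Reactants: 14 10-bromo-12-hydroxy-2-epi-cedr-8-en-11-one; 15 8-bromo-12-hydroxy-2-epi-cedr-9-en-11-one
Product: 16 12-hydroxy-2-epi-cedr-8-en-11-one
Conditions: Bu3SnH, AIBN (cat.), toluene, 80 °C
Reagents that add atoms: none
Why: Radical-chain dehalogenation with tin hydride, in which both allylic bromides give the same C8–C9–C10 allyl radical; it should take hydrogen at the secondary terminus C10 and leave the more substituted C8=C9 olefin.

Step 9
Reactants: 16 12-hydroxy-2-epi-cedr-8-en-11-one
Product: 18 2-epi-cedr-8-en-12-ol, via C11 hydrazone 17 (not isolated)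
Conditions: N2H4·H2O, KOH, diethylene glycol, 130 °C, then 200 °C
Reagents that add atoms: none
Why: Wolff–Kishner reduction (Huang-Minlon procedure) of the bridge ketone, which cannot enolise towards quaternary C1 or bridgehead C7, so the olefin stays in place and no stereocentre is touched.

Step 10
Reactants: 18 2-epi-cedr-8-en-12-ol
Product: 19 12-(tert-butyldimethylsilyloxy)-2-epi-cedr-8-ene
Conditions: TBSCl, imidazole, DMF, rt
Reagents that add atoms: tert-butyldimethylsilyl chloride, CC(C)(C)[Si](C)(C)Cl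
Why: Standard silylation of the primary alcohol protects C12 through the oxidations at C10 and C15.

Step 11
Reactants: 19 12-(tert-butyldimethylsilyloxy)-2-epi-cedr-8-ene
Product: 20 12-(tert-butyldimethylsilyloxy)-2-epi-cedr-8-en-10-one
Conditions: Rh2(cap)4 (1 mol %), t-BuOOH (5 equiv), K2CO3 (0.5 equiv), CH2Cl2, rt
Reagents that add atoms: tert-butyl hydroperoxide, CC(C)(C)OO
Why: Dirhodium-caprolactamate/hydroperoxide allylic oxidation, in which the tert-butylperoxyl radical abstracts hydrogen from the only ring allylic methylene (C10) and oxygen enters at that less hindered terminus to give the conjugated enone.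

Step 12
Reactants: 20 12-(tert-butyldimethylsilyloxy)-2-epi-cedr-8-en-10-one
Product: 21 12-(tert-butyldimethylsilyloxy)-10-oxo-2-epi-cedr-8-en-15-al
Conditions: SeO2 (1.5 equiv), 1,4-dioxane, 90 °C
Reagents that add atoms: selenium dioxide, O=[Se]=O
Why: Riley oxidation at the vinylogous position: the enone can enolise only through its β-methyl group C15 (C1 is quaternary, C7 a bridgehead), so selenium dioxide takes that methyl to the aldehyde as in the known oxidation of β-methyl cycloalkenones to formyl enones.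

Step 13
Reactants: 21 12-(tert-butyldimethylsilyloxy)-10-oxo-2-epi-cedr-8-en-15-al
Product: 22 (10S)-12-(tert-butyldimethylsilyloxy)-2-epi-cedr-8-ene-10,15-diol
Conditions: NaBH4, CeCl3·7H2O, MeOH, −78 → −40 °C
Reagents that add atoms: none
Why: Luche 1,2-reduction of both carbonyl groups; hydride should reach C10 from the exo face (the C11 side, antiperiplanar to the C1–C5 bond, as in exo attack on norbornan-2-ones) because the endo face is screened by the C5–C6 bridge and its endo methyl, which places the hydroxyl equatorial on the side of that bridge (10S).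

Step 14
Reactants: 22 (10S)-12-(tert-butyldimethylsilyloxy)-2-epi-cedr-8-ene-10,15-diol
Product: 23 (10S)-12-(tert-butyldimethylsilyloxy)-10-hydroxy-2-epi-cedr-8-en-15-al
Conditions: TEMPO (10 mol %), PhI(OAc)2 (1.1 equiv), CH2Cl2, 0 °C → rt
Reagents that add atoms: none
Why: Oxoammonium oxidation is far faster for the unhindered primary allylic alcohol than for the secondary alcohol next to quaternary C1, so only C15 should be taken to the aldehyde.

Step 15
Reactants: 24 palmitoleic acid, (9Z)-hexadec-9-enoic acid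
Product: 25 (9Z)-16-hydroxyhexadec-9-enoic acid
Conditions: resting E. coli cells co-expressing a CYP153A ω-hydroxylase–reductase fusion and glucose dehydrogenase, D-glucose, air, phosphate buffer pH 7.4, 30 °C
Reagents that add atoms: dioxygen, O=O
Why: Enzymatic terminal hydroxylation by a CYP153A-type ω-hydroxylase, whose narrow substrate channel presents only the methyl end of C12–C18 fatty acids to the haem oxidant, so the Z olefin and the allylic positions are left alone.

Step 16
Reactants: 25 (9Z)-16-hydroxyhexadec-9-enoic acid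
Product: 27 (9Z)-16-(tert-butyldiphenylsilyloxy)hexadec-9-enoic acid, via bis-silyl derivative 26 (not isolated)
Conditions: TBDPSCl (2.2 equiv), imidazole, DMF, rt; then K2CO3, MeOH/THF/H2O, rt; pH 4
Reagents that add atoms: tert-butyldiphenylsilyl chloride, CC(C)(C)[Si](Cl)(c1ccccc1)c1ccccc1
Why: Silylation of hydroxyl and carboxyl groups followed by hydrolysis of the labile silyl ester, which leaves the robust primary silyl ether.

Step 17
Reactants: 23 (10S)-12-(tert-butyldimethylsilyloxy)-10-hydroxy-2-epi-cedr-8-en-15-al; 27 (9Z)-16-(tert-butyldiphenylsilyloxy)hexadec-9-enoic acid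
Product: 29 (10S)-12-(tert-butyldimethylsilyloxy)-15-oxo-2-epi-cedr-8-en-10-yl (9Z)-16-(tert-butyldiphenylsilyloxy)hexadec-9-enoate, via mixed trichlorobenzoic anhydride 28 (not isolated)
Conditions: 27, 2,4,6-Cl3C6H2COCl, Et3N, toluene, rt; then 23, DMAP, toluene, rt → 40 °C
Reagents that add atoms: none
Why: Yamaguchi esterification: the acid is activated as its 2,4,6-trichlorobenzoyl mixed anhydride and passed by DMAP to the hindered secondary alcohol, with retention at C10 because the C10–O bond is never broken.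

Step 18
Reactants: 29 (10S)-12-(tert-butyldimethylsilyloxy)-15-oxo-2-epi-cedr-8-en-10-yl (9Z)-16-(tert-butyldiphenylsilyloxy)hexadec-9-enoate
Product: 30 (10S)-12-(tert-butyldimethylsilyloxy)-10-{[(9Z)-16-(tert-butyldiphenylsilyloxy)hexadec-9-enoyl]oxy}-2-epi-cedr-8-en-15-oic acid
Conditions: NaClO2, NaH2PO4, 2-methyl-2-butene (excess), t-BuOH/H2O, 0 °C → rt
Reagents that add atoms: sodium chlorite, [Na+].[O-]Cl=O
Why: Pinnick oxidation turns the enal into the acid under buffered conditions, and 2-methyl-2-butene removes hypochlorous acid before it can attack the Z olefin.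

Step 19
Reactants: 30 (10S)-12-(tert-butyldimethylsilyloxy)-10-{[(9Z)-16-(tert-butyldiphenylsilyloxy)hexadec-9-enoyl]oxy}-2-epi-cedr-8-en-15-oic acid
Product: 31 (10S)-10-{[(9Z)-16-(tert-butyldiphenylsilyloxy)hexadec-9-enoyl]oxy}-12-hydroxy-2-epi-cedr-8-en-15-oic acid
Conditions: AcOH/THF/H2O (3:1:1), 30 °C
Reagents that add atoms: none
Why: Acid-catalysed hydrolysis cleaves a primary TBS ether much faster than a primary TBDPS ether, and the absence of base and of alcohol solvent avoids acyl migration from C10 and esterification of the acid.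

Step 20
Reactants: 31 (10S)-10-{[(9Z)-16-(tert-butyldiphenylsilyloxy)hexadec-9-enoyl]oxy}-12-hydroxy-2-epi-cedr-8-en-15-oic acid
Product: 32 (10S)-10-{[(9Z)-16-(tert-butyldiphenylsilyloxy)hexadec-9-enoyl]oxy}-12-oxo-2-epi-cedr-8-en-15-oic acid
Conditions: Dess–Martin periodinane, CH2Cl2, 0 °C → rt; aq. Na2S2O3/phosphate pH 6 work-up
Reagents that add atoms: none
Why: Dess–Martin oxidation of the primary alcohol runs under neutral to weakly acidic conditions, so the new aldehyde should not enolise at C2, and the free carboxylic acid is tolerated.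

Step 21
Reactants: 32 (10S)-10-{[(9Z)-16-(tert-butyldiphenylsilyloxy)hexadec-9-enoyl]oxy}-12-oxo-2-epi-cedr-8-en-15-oic acid
Product: 33 target CNP0214056.2, (1S,2S,5S,7R,10S)-2-formyl-10-{[(9Z)-16-hydroxyhexadec-9-enoyl]oxy}-6,6-dimethyltricyclo[5.3.1.0^1,5]undec-8-ene-8-carboxylic acid
Conditions: HF·pyridine, THF, 0 °C → rt
Reagents that add atoms: none
Why: Fluoride-mediated cleavage of the TBDPS ether in an acidic medium, in which the α-stereocentre of the aldehyde, the C10 ester and the Z olefin should be stable.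

Compound list
1 | 2'-hydroxy-4'-methylacetophenone | CC(=O)c1ccc(C)cc1O | starting material
2 | prenyl bromide (1-bromo-3-methylbut-2-ene) | CC(C)=CCBr | starting material
3 | 1-(2-hydroxy-4-methylphenyl)-5-methylhex-4-en-1-one | CC(C)=CCCC(=O)c1ccc(C)cc1O | intermediate
4 | 1-[2-(tert-butyldimethylsilyloxy)-4-methylphenyl]-5-methylhex-4-en-1-one | CC(C)=CCCC(=O)c1ccc(C)cc1O[Si](C)(C)C(C)(C)C | intermediate
5 | methyltriphenylphosphonium bromide | C[P+](c1ccccc1)(c1ccccc1)c1ccccc1.[Br-] | starting material
6 | methylenetriphenylphosphorane | C=P(c1ccccc1)(c1ccccc1)c1ccccc1 | intermediate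
7 | tert-butyldimethyl[5-methyl-2-(6-methylhepta-1,5-dien-2-yl)phenoxy]silane | CC(C)=CCCC(=C)c1ccc(C)cc1O[Si](C)(C)C(C)(C)C | intermediate
8 | (S)-2-{2-[2-(tert-butyldimethylsilyloxy)-4-methylphenyl]-6-methylhept-5-enyl}-4,4,5,5-tetramethyl-1,3,2-dioxaborolane | CC1(C)OB(C[C@@H](CCC=C(C)C)c2ccc(C)cc2O[Si](C)(C)C(C)(C)C)OC1(C)C | intermediate
9 | (S)-2-[2-(tert-butyldimethylsilyloxy)-4-methylphenyl]-6-methylhept-5-en-1-ol | OC[C@@H](CCC=C(C)C)c1ccc(C)cc1O[Si](C)(C)C(C)(C)C | intermediate
10 | (S)-2-(2-hydroxy-4-methylphenyl)-6-methylhept-5-en-1-ol | OC[C@@H](CCC=C(C)C)c1ccc(C)cc1O | intermediate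
11 | (S)-6-methyl-3-(4-methylpent-3-enyl)-2,3-dihydrobenzofuran | Cc1ccc2c(c1)OC[C@H]2CCC=C(C)C | intermediate
12 | meta photoadduct A: bonds C1–C5 and C6–C7, cyclopropane C7–C8–C11, olefin C9=C10, cis-fused oxolane O–C12–C2–C1–C11 | C[C@]12C=C[C@@]34[C@H]5CO[C@]32[C@@H]1C(C)(C)[C@@H]4CC5 | intermediate
13 | meta photoadduct B: bonds C1–C5 and C6–C7, cyclopropane C1–C10–C11, olefin C8=C9, cis-fused oxolane O–C12–C2–C1–C11 | CC1=C[C@@H]2[C@@]34[C@H]5CO[C@@]23[C@@H]1C(C)(C)[C@@H]4CC5 | intermediate
14 | 10-bromo-12-hydroxy-2-epi-cedr-8-en-11-one (C10 configuration undefined) | CC1(C)[C@H]2C(=O)[C@@]3(C(Br)C=C2C)[C@@H](CO)CC[C@@H]13 | intermediate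
15 | 8-bromo-12-hydroxy-2-epi-cedr-9-en-11-one (C8 configuration undefined) | CC1(C)[C@H]2C(=O)[C@@]3(C=CC2(C)Br)[C@@H](CO)CC[C@@H]13 | intermediate
16 | 12-hydroxy-2-epi-cedr-8-en-11-one | CC1(C)[C@H]2C(=O)[C@@]3(CC=C2C)[C@@H](CO)CC[C@@H]13 | intermediate
17 | 12-hydroxy-2-epi-cedr-8-en-11-one hydrazone | CC1(C)[C@H]2C(=NN)[C@@]3(CC=C2C)[C@@H](CO)CC[C@@H]13 | intermediate
18 | 2-epi-cedr-8-en-12-ol | CC1(C)[C@H]2C[C@@]3(CC=C2C)[C@@H](CO)CC[C@@H]13 | intermediate
19 | 12-(tert-butyldimethylsilyloxy)-2-epi-cedr-8-ene | CC1(C)[C@H]2C[C@@]3(CC=C2C)[C@@H](CO[Si](C)(C)C(C)(C)C)CC[C@@H]13 | intermediate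
20 | 12-(tert-butyldimethylsilyloxy)-2-epi-cedr-8-en-10-one | CC1(C)[C@H]2C[C@@]3(C(=O)C=C2C)[C@@H](CO[Si](C)(C)C(C)(C)C)CC[C@@H]13 | intermediate
21 | 12-(tert-butyldimethylsilyloxy)-10-oxo-2-epi-cedr-8-en-15-al | CC1(C)[C@H]2C[C@@]3(C(=O)C=C2C=O)[C@@H](CO[Si](C)(C)C(C)(C)C)CC[C@@H]13 | intermediate
22 | (10S)-12-(tert-butyldimethylsilyloxy)-2-epi-cedr-8-ene-10,15-diol | CC1(C)[C@H]2C[C@@]3([C@@H](O)C=C2CO)[C@@H](CO[Si](C)(C)C(C)(C)C)CC[C@@H]13 | intermediate
23 | (10S)-12-(tert-butyldimethylsilyloxy)-10-hydroxy-2-epi-cedr-8-en-15-al | CC1(C)[C@H]2C[C@@]3([C@@H](O)C=C2C=O)[C@@H](CO[Si](C)(C)C(C)(C)C)CC[C@@H]13 | intermediate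
24 | palmitoleic acid, (9Z)-hexadec-9-enoic acid | CCCCCC/C=C\CCCCCCCC(=O)O | starting material
25 | (9Z)-16-hydroxyhexadec-9-enoic acid | OCCCCCC/C=C\CCCCCCCC(=O)O | intermediate
26 | tert-butyldiphenylsilyl (9Z)-16-(tert-butyldiphenylsilyloxy)hexadec-9-enoate | CC(C)(C)[Si](c1ccccc1)(c1ccccc1)OCCCCCC/C=C\CCCCCCCC(=O)O[Si](c1ccccc1)(c1ccccc1)C(C)(C)C | intermediate
27 | (9Z)-16-(tert-butyldiphenylsilyloxy)hexadec-9-enoic acid | CC(C)(C)[Si](c1ccccc1)(c1ccccc1)OCCCCCC/C=C\CCCCCCCC(=O)O | intermediate
28 | (9Z)-16-(tert-butyldiphenylsilyloxy)hexadec-9-enoic 2,4,6-trichlorobenzoic anhydride | CC(C)(C)[Si](c1ccccc1)(c1ccccc1)OCCCCCC/C=C\CCCCCCCC(=O)OC(=O)c1c(Cl)cc(Cl)cc1Cl | intermediate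
29 | (10S)-12-(tert-butyldimethylsilyloxy)-15-oxo-2-epi-cedr-8-en-10-yl (9Z)-16-(tert-butyldiphenylsilyloxy)hexadec-9-enoate | CC1(C)[C@H]2C[C@@]3([C@@H](OC(=O)CCCCCCC/C=C\CCCCCCO[Si](c4ccccc4)(c4ccccc4)C(C)(C)C)C=C2C=O)[C@@H](CO[Si](C)(C)C(C)(C)C)CC[C@@H]13 | intermediate
30 | (10S)-12-(tert-butyldimethylsilyloxy)-10-{[(9Z)-16-(tert-butyldiphenylsilyloxy)hexadec-9-enoyl]oxy}-2-epi-cedr-8-en-15-oic acid | CC1(C)[C@H]2C[C@@]3([C@@H](OC(=O)CCCCCCC/C=C\CCCCCCO[Si](c4ccccc4)(c4ccccc4)C(C)(C)C)C=C2C(=O)O)[C@@H](CO[Si](C)(C)C(C)(C)C)CC[C@@H]13 | intermediate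
31 | (10S)-10-{[(9Z)-16-(tert-butyldiphenylsilyloxy)hexadec-9-enoyl]oxy}-12-hydroxy-2-epi-cedr-8-en-15-oic acid | CC1(C)[C@H]2C[C@@]3([C@@H](OC(=O)CCCCCCC/C=C\CCCCCCO[Si](c4ccccc4)(c4ccccc4)C(C)(C)C)C=C2C(=O)O)[C@@H](CO)CC[C@@H]13 | intermediate
32 | (10S)-10-{[(9Z)-16-(tert-butyldiphenylsilyloxy)hexadec-9-enoyl]oxy}-12-oxo-2-epi-cedr-8-en-15-oic acid | CC1(C)[C@H]2C[C@@]3([C@@H](OC(=O)CCCCCCC/C=C\CCCCCCO[Si](c4ccccc4)(c4ccccc4)C(C)(C)C)C=C2C(=O)O)[C@@H](C=O)CC[C@@H]13 | intermediate
33 | CNP0214056.2, (1S,2S,5S,7R,10S)-2-formyl-10-{[(9Z)-16-hydroxyhexadec-9-enoyl]oxy}-6,6-dimethyltricyclo[5.3.1.0^1,5]undec-8-ene-8-carboxylic acid | CC1(C)[C@H]2C[C@@]3([C@@H](OC(=O)CCCCCCC/C=C\CCCCCCO)C=C2C(=O)O)[C@@H](C=O)CC[C@@H]13 | target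

Total step count: 21. Longest linear sequence: 19 steps (steps 1–14 and 17–21); the side chain takes 2 steps (15 and 16).

Steps most likely to fail

1. Step 6 (Proposed new method). The excited dihydrobenzofuran may decay by homolysis of the aryl ether C–O bond, add in the ortho mode, or fail to reach the exciplex geometry because the chain is held on a ring, so that little meta adduct forms.
Fallback with known chemistry, setting out from 7 and coming back at 16: the open-chain form of the same photoreaction, in which allylic strain turns C12 away from the alkoxy group, so the mirror-image benzylic centre is needed and C2 is corrected afterwards. Step 4 is run on 7 with the mirror-image ligand and gives, through the (R)-pinacol boronate F1 and the (R)-silyl ether alcohol F2, the (R)-diol F3. Selective O-methylation of the phenol (MeI, K2CO3, acetone) gives (R)-2-(2-methoxy-4-methylphenyl)-6-methylhept-5-en-1-ol F4, and acetylation (Ac2O, pyridine) gives its acetate F5. Irradiation at 254 nm in pentane, the established meta photocycloaddition of ortho-alkoxy 5-arylpent-2-enes, should give the C11-methoxy adduct with cyclopropane C7–C8–C11 F6 and the C11-methoxy adduct with cyclopropane C1–C10–C11 F7, both with C1, C5 and C7 as in the main route but C12 on the C10 face. Bromine (CH2Cl2, −78 °C) opens both with loss of the methyl group to 10-bromo-11-oxocedr-8-en-12-yl acetate F8 and 8-bromo-11-oxocedr-9-en-12-yl acetate F9, and Bu3SnH/AIBN reduces both to 11-oxocedr-8-en-12-yl acetate F10. Methanolysis (K2CO3, MeOH) gives 12-hydroxycedr-8-en-11-one F11 and Dess–Martin oxidation gives 11-oxocedr-8-en-12-al F12. Equilibration at C2 (K2CO3, MeOH) should favour 11-oxo-2-epi-cedr-8-en-12-al F13, the only epimer that can be stabilised by internal hemiacetal formation between C12 and C11; unchanged F12 is recycled. NaBH4 at −78 °C reduces the aldehyde of F13 to 16.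

2. Step 12. Enolisation towards C15 may be sluggish, and forcing conditions may bring over-oxidation or acid-induced loss of the silyl ether.
Fallback, setting out from 20 and coming back at 22: TBSOTf/Et3N converts 20, which can be deprotonated only at C15, into the extended silyl dienol ether 10,12-bis(tert-butyldimethylsilyloxy)-2-epi-cedra-8(15),9-diene F14. Peracid (mCPBA, NaHCO3, CH2Cl2, −20 °C, then dilute acid) oxidises the terminal carbon (vinylogous Rubottom oxidation, the γ-hydroxylation known for dienol ethers of cyclic enones) to 12-(tert-butyldimethylsilyloxy)-15-hydroxy-2-epi-cedr-8-en-10-one F15. Luche reduction of F15, with the facial argument of step 13, gives 22.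

3. Step 13. Facial selectivity at C10 may be poor if the silyloxymethyl group on C2 screens the exo face and hydride also arrives from the endo face.
Fallback, setting out from 20 and coming back at 22: C10 is set under catalyst control at the simple enone stage, before C15 is oxidised. CBS reduction of 20 (oxazaborolidine antipode matched to the 10S product, catecholborane, toluene, −78 °C) gives (10S)-12-(tert-butyldimethylsilyloxy)-2-epi-cedr-8-en-10-ol F16. Catalytic SeO2 with t-BuOOH (CH2Cl2, rt) then hydroxylates C15, the only methyl on the more substituted olefin carbon, and gives 22.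

Further compounds
F1 | step 6 | (R)-2-{2-[2-(tert-butyldimethylsilyloxy)-4-methylphenyl]-6-methylhept-5-enyl}-4,4,5,5-tetramethyl-1,3,2-dioxaborolane | CC1(C)OB(C[C@H](CCC=C(C)C)c2ccc(C)cc2O[Si](C)(C)C(C)(C)C)OC1(C)C
F2 | step 6 | (R)-2-[2-(tert-butyldimethylsilyloxy)-4-methylphenyl]-6-methylhept-5-en-1-ol | OC[C@H](CCC=C(C)C)c1ccc(C)cc1O[Si](C)(C)C(C)(C)C
F3 | step 6 | (R)-2-(2-hydroxy-4-methylphenyl)-6-methylhept-5-en-1-ol | OC[C@H](CCC=C(C)C)c1ccc(C)cc1O
F4 | step 6 | (R)-2-(2-methoxy-4-methylphenyl)-6-methylhept-5-en-1-ol | OC[C@H](CCC=C(C)C)c1ccc(C)cc1OC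
F5 | step 6 | (R)-2-(2-methoxy-4-methylphenyl)-6-methylhept-5-enyl acetate | CC(=O)OC[C@H](CCC=C(C)C)c1ccc(C)cc1OC
F6 | step 6 | C11-methoxy meta adduct with cyclopropane C7–C8–C11, olefin C9=C10 and acetoxymethyl C12 on the C10 face | C[C@]12C=C[C@@]34[C@H](COC(C)=O)CC[C@H]4C(C)(C)[C@H]1[C@@]32OC
F7 | step 6 | C11-methoxy meta adduct with cyclopropane C1–C10–C11, olefin C8=C9 and acetoxymethyl C12 on the C10 face | CC1=C[C@@H]2[C@@]34[C@H](COC(C)=O)CC[C@H]4C(C)(C)[C@H]1[C@]23OC
F8 | step 6 | 10-bromo-11-oxocedr-8-en-12-yl acetate (C10 configuration undefined) | CC1(C)[C@H]2C(=O)[C@@]3(C(Br)C=C2C)[C@H](COC(C)=O)CC[C@@H]13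
F9 | step 6 | 8-bromo-11-oxocedr-9-en-12-yl acetate (C8 configuration undefined) | CC1(C)[C@H]2C(=O)[C@@]3(C=CC2(C)Br)[C@H](COC(C)=O)CC[C@@H]13
F10 | step 6 | 11-oxocedr-8-en-12-yl acetate | CC1(C)[C@H]2C(=O)[C@@]3(CC=C2C)[C@H](COC(C)=O)CC[C@@H]13
F11 | step 6 | 12-hydroxycedr-8-en-11-one | CC1(C)[C@H]2C(=O)[C@@]3(CC=C2C)[C@H](CO)CC[C@@H]13
F12 | step 6 | 11-oxocedr-8-en-12-al | CC1(C)[C@H]2C(=O)[C@@]3(CC=C2C)[C@H](C=O)CC[C@@H]13
F13 | step 6 | 11-oxo-2-epi-cedr-8-en-12-al | CC1(C)[C@H]2C(=O)[C@@]3(CC=C2C)[C@@H](C=O)CC[C@@H]13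
F14 | step 12 | 10,12-bis(tert-butyldimethylsilyloxy)-2-epi-cedra-8(15),9-diene | CC1(C)[C@H]2C[C@@]3(C(O[Si](C)(C)C(C)(C)C)=CC2=C)[C@@H](CO[Si](C)(C)C(C)(C)C)CC[C@@H]13
F15 | step 12 | 12-(tert-butyldimethylsilyloxy)-15-hydroxy-2-epi-cedr-8-en-10-one | CC1(C)[C@H]2C[C@@]3(C(=O)C=C2CO)[C@@H](CO[Si](C)(C)C(C)(C)C)CC[C@@H]13
F16 | step 13 | (10S)-12-(tert-butyldimethylsilyloxy)-2-epi-cedr-8-en-10-ol | CC1(C)[C@H]2C[C@@]3([C@@H](O)C=C2C)[C@@H](CO[Si](C)(C)C(C)(C)C)CC[C@@H]13
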